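**Retrosynthetic overview** (germacrane numbering: C1 ketone, C2, C3, C4 with methyl C15, C5, C6 lactone O‑carbon, C7, C8 methacrylate carbinol, C9, C10 with methyl C14, C11, C12 lactone C=O, C13 CH2OAc)
1. Target ⇐ acetylations, desilylation, desulfonylation ⇐ ten‑membered 2‑phenylsulfonyl 1‑ketone, closed last at C2–C3 by intramolecular Tsuji–Trost alkylation of the C2 β‑keto‑sulfone carbanion on the η3‑allyl C3–C4–C5 made from a C5 allylic carbonate; the 1,3‑transposition creates the 4E alkene.
2. Enabling feature: C10 is fully substituted, so the C1 carbonyl gives a stabilised carbanion only at C2; C3 is the free terminus of the allyl unit C3–C4(CH3)–C5, whose other end C5 lies next to the lactone carbinol C6 and can carry the leaving group; the butenolide ring (O–C6–C7=C11–C12) is already in place.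
3. Seco precursor ⇐ vinylogous Mukaiyama aldol of a 2‑silyloxyfuran with methacrolein (C5–C6, sets C6, regenerates the butenolide) ⇐ furyl Grignard + aldehyde (C7–C8), oxidation, CBS reduction (C8).
4. Aldehyde fragment ⇐ (S)‑lactic acid (C10 by self‑regeneration of stereocentres, sulfone by Claisen acylation); furan fragment ⇐ 2‑butyne‑1,4‑diol (carbonylation to an allenoate, iodolactonisation).
5. Ring order: butenolide (step 9, stored as aromatic silyloxyfuran in steps 10–14, re‑formed in step 15), then the ten‑membered carbocycle (step 18).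

Key step: step 18

Assumption: the sense of induction of the chiral bisphosphoramide in step 15 is taken from simpler 2‑silyloxyfurans (the mirror‑image catalyst is used if it proves opposite); the configuration drawn at the C5 carbinol (24–27) and the Z enol‑ether geometry (9–26) are arbitrary, since both elements are erased later.

Step 1
Reactants: 1 (S)-lactic acid; 2 pivalaldehyde
Product: 3 (2S,5S)-2-tert-butyl-5-methyl-1,3-dioxolan-4-one
Conditions: TsOH·H2O (cat.), H2SO4 (cat.), pentane, reflux, Dean–Stark; crystallisation at −78 °C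
Reagents that add atoms: none
Why: Acid‑catalysed acetalisation of the α‑hydroxy acid gives the dioxolanone, whose cis (2S,5S) isomer is enriched by crystallisation so that the lactic acid configuration is stored in the acetal centre (self‑regeneration of stereocentres).

Step 2
Reactants: 3 (2S,5S)-2-tert-butyl-5-methyl-1,3-dioxolan-4-one; 4 allyl bromide
Product: 6 (2S,5R)-5-allyl-2-tert-butyl-5-methyl-1,3-dioxolan-4-one, via lithium enolate 5 (not isolated)
Conditions: LiN(i-Pr)2, THF, −78 °C; then 4, −78 → −30 °C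
Reagents that add atoms: none
Why: Enolate alkylation in which allyl bromide should attack the planar enolate on the face opposite the tert‑butyl group, which sets the quaternary C10 in the R configuration of the target.

Step 3
Reactants: 6 (2S,5R)-5-allyl-2-tert-butyl-5-methyl-1,3-dioxolan-4-one; 7 methyl phenyl sulfone
Product: 8 (R)-3-hydroxy-3-methyl-1-(phenylsulfonyl)hex-5-en-2-one
Conditions: 7 (3.5 equiv), n-BuLi (3.4 equiv), THF, −78 °C; then 6, −78 → 0 °C; aq. NH4Cl
Reagents that add atoms: none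
Why: Claisen‑type acylation of the sulfonyl carbanion by the activated acetal ester, the product being protected as its enolate while the hemiacetal collapses to pivalaldehyde and the tertiary alkoxide, with C10 untouched.

Step 4
Reactants: 8 (R)-3-hydroxy-3-methyl-1-(phenylsulfonyl)hex-5-en-2-one
Product: 9 (1Z,3R)-3-methyl-1-(phenylsulfonyl)-2,3-bis(triethylsilyloxy)hexa-1,5-diene
Conditions: TESOTf (2.5 equiv), Et3N, CH2Cl2, −78 → 0 °C
Reagents that add atoms: triethylsilyl trifluoromethanesulfonate (TESOTf), CC[Si](CC)(CC)OS(=O)(=O)C(F)(F)F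
Why: Silyl triflate/amine O‑silylation turns the β‑keto sulfone into its silyl enol ether and the tertiary alcohol into its TES ether, masking the acidic C2 position so that the later C8 aldehyde cannot undergo an intramolecular aldol reaction.

Step 5
Reactants: 9 (1Z,3R)-3-methyl-1-(phenylsulfonyl)-2,3-bis(triethylsilyloxy)hexa-1,5-diene
Product: 11 (3R,4Z)-3-methyl-5-(phenylsulfonyl)-3,4-bis(triethylsilyloxy)pent-4-enal, via ozonide 10 (not isolated)
Conditions: O3, CH2Cl2, pyridine, Sudan red 7B, −78 °C; then PPh3, −78 °C → rt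
Reagents that add atoms: ozone, [O-][O+]=O
Why: Indicator‑controlled ozonolysis with reductive work‑up should cleave the unhindered terminal alkene in preference to the sulfonyl‑deactivated, hindered enol ether and unveil C8 as the aldehyde.

Step 6
Reactants: 12 2-butyne-1,4-diol
Product: 13 4-(tert-butyldiphenylsilyloxy)but-2-yn-1-ol
Conditions: 12 (3 equiv), TBDPSCl (1 equiv), imidazole, DMF, 0 °C → rt
Reagents that add atoms: tert-butyl(chloro)diphenylsilane (TBDPSCl), CC(C)(C)[Si](Cl)(c1ccccc1)c1ccccc1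
Why: Statistical monosilylation with excess diol protects the future C13 oxygen as a robust ether that is a poor leaving group in all later basic and palladium steps.

Step 7
Reactants: 13 4-(tert-butyldiphenylsilyloxy)but-2-yn-1-ol
Product: 14 4-(tert-butyldiphenylsilyloxy)but-2-yn-1-yl methyl carbonate
Conditions: ClCO2Me, pyridine, CH2Cl2, 0 °C
Reagents that add atoms: methyl chloroformate, COC(=O)Cl
Why: O‑acylation to the propargylic carbonate installs the leaving group for the carbonylation.

Step 8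
Reactants: 14 4-(tert-butyldiphenylsilyloxy)but-2-yn-1-yl methyl carbonate
Product: 15 methyl 2-[(tert-butyldiphenylsilyloxy)methyl]buta-2,3-dienoate
Conditions: Pd(OAc)2 (2 mol%), PPh3 (8 mol%), CO (5 atm), MeOH, 45 °C
Reagents that add atoms: carbon monoxide, [C-]#[O+]
Why: Palladium‑catalysed carbonylation of a propargylic carbonate, in which zerovalent palladium adds in SN2′ fashion to give an allenylpalladium species, CO inserts and the liberated methoxide gives the 2,3‑dienoate with C12 on C11.

Step 9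
Reactants: 15 methyl 2-[(tert-butyldiphenylsilyloxy)methyl]buta-2,3-dienoate
Product: 16 3-[(tert-butyldiphenylsilyloxy)methyl]-4-iodofuran-2(5H)-one
Conditions: I2 (1.5 equiv), MeCN, rt, dark
Reagents that add atoms: iodine, II
Why: Iodolactonisation of the 2,3‑allenoate, in which the ester carbonyl oxygen closes the five‑membered ring (5‑endo) onto the iodonium‑activated terminal allene bond and iodide removes the methyl group, giving the butenolide with iodine at C7.

Step 10
Reactants: 16 3-[(tert-butyldiphenylsilyloxy)methyl]-4-iodofuran-2(5H)-one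
Product: 17 2-(tert-butyldimethylsilyloxy)-3-[(tert-butyldiphenylsilyloxy)methyl]-4-iodofuran
Conditions: TBSOTf, Et3N, CH2Cl2, 0 °C
Reagents that add atoms: tert-butyldimethylsilyl trifluoromethanesulfonate (TBSOTf), CC(C)(C)[Si](C)(C)OS(=O)(=O)C(F)(F)F
Why: Soft enolisation and O‑silylation give the aromatic 2‑silyloxyfuran, which masks the lactone and makes the iodide an ordinary heteroaryl halide, whereas a 4‑metallated butenolide would open by β‑elimination of the ring oxygen.

Step 11
Reactants: 17 2-(tert-butyldimethylsilyloxy)-3-[(tert-butyldiphenylsilyloxy)methyl]-4-iodofuran; 11 (3R,4Z)-3-methyl-5-(phenylsulfonyl)-3,4-bis(triethylsilyloxy)pent-4-enal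
Product: 19 (3R,4Z)-1-[5-(tert-butyldimethylsilyloxy)-4-((tert-butyldiphenylsilyloxy)methyl)furan-3-yl]-3-methyl-5-(phenylsulfonyl)-3,4-bis(triethylsilyloxy)pent-4-en-1-ol (C1 epimers), via furylmagnesium chloride 18 (not isolated)
Conditions: i-PrMgCl·LiCl, THF, −40 °C; then 11, −78 → −20 °C; aq. NH4Cl
Reagents that add atoms: none
Why: Iodine–magnesium exchange and Grignard addition to the aldehyde form the C7–C8 bond, the uncontrolled carbinol centre being corrected in the next two steps.

Step 12
Reactants: 19 carbinol (C1 epimers)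
Product: 20 (3R,4Z)-1-[5-(tert-butyldimethylsilyloxy)-4-((tert-butyldiphenylsilyloxy)methyl)furan-3-yl]-3-methyl-5-(phenylsulfonyl)-3,4-bis(triethylsilyloxy)pent-4-en-1-one
Conditions: MnO2 (activated, excess), CH2Cl2, rt
Reagents that add atoms: none
Why: MnO2 oxidation of the heteroaryl (benzylic‑type) carbinol gives the ketone and erases the C8 mixture under neutral conditions that the silyl enol ethers should survive.

Step 13
Reactants: 20 furyl ketone
Product: 21 (1S,3R,4Z)-1-[5-(tert-butyldimethylsilyloxy)-4-((tert-butyldiphenylsilyloxy)methyl)furan-3-yl]-3-methyl-5-(phenylsulfonyl)-3,4-bis(triethylsilyloxy)pent-4-en-1-ol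
Conditions: (R)-2-methyl-CBS-oxazaborolidine (0.3 equiv), BH3·SMe2, toluene, −30 °C; MeOH quench
Reagents that add atoms: none
Why: Corey–Bakshi–Shibata reduction, in which the furyl group acts as the large and the CH2 group as the small substituent, so that the (R)‑oxazaborolidine should give the (S)‑carbinol at C8 (as acetophenone gives (S)‑1‑phenylethanol) under reagent control.

Step 14
Reactants: 21 (1S)-alcohol
Product: 22 (1S,3R,4Z)-1-[5-(tert-butyldimethylsilyloxy)-4-((tert-butyldiphenylsilyloxy)methyl)furan-3-yl]-3-methyl-5-(phenylsulfonyl)-3,4-bis(triethylsilyloxy)pent-4-en-1-yl methacrylate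
Conditions: methacryloyl chloride, Et3N, DMAP (cat.), CH2Cl2, 0 °C
Reagents that add atoms: methacryloyl chloride, C=C(C)C(Cl)=O
Why: Acylation installs the final C8 ester now, while the lactone is still stored as the base‑stable silyloxyfuran, and blocks the C8 oxygen from attacking the later allyl complex.

Step 15
Reactants: 22 furyl methacrylate; 23 methacrolein
Product: 25 (1S,3R,4Z)-1-{(2S)-4-[(tert-butyldiphenylsilyloxy)methyl]-2-[(1S)-1-hydroxy-2-methylprop-2-enyl]-5-oxo-2,5-dihydrofuran-3-yl}-3-methyl-5-(phenylsulfonyl)-3,4-bis(triethylsilyloxy)pent-4-en-1-yl methacrylate, via trichlorosilyl ether 24 (not isolated)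
Conditions: 23 (2 equiv), SiCl4 (1.5 equiv), (R,R)-binaphthyldiamine-derived bisphosphoramide (10 mol%), i-Pr2NEt (0.2 equiv), CH2Cl2, −78 °C; aq. NaHCO3
Reagents that add atoms: none
Why: Catalytic enantioselective vinylogous Mukaiyama aldol (Lewis‑base‑activated SiCl4), in which γ‑attack of the silyloxyfuran on methacrolein forms C5–C6 and regenerates the butenolide, the chiral catalyst choosing the furan face that sets C6, while the carbinol configuration at C5 is of no consequence.

Step 16
Reactants: 25 butenolide alcohol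
Product: 26 (1S,3R,4Z)-1-{(2S)-4-[(tert-butyldiphenylsilyloxy)methyl]-2-[(1S)-1-(methoxycarbonyloxy)-2-methylprop-2-enyl]-5-oxo-2,5-dihydrofuran-3-yl}-3-methyl-5-(phenylsulfonyl)-3,4-bis(triethylsilyloxy)pent-4-en-1-yl methacrylate
Conditions: ClCO2Me, pyridine, DMAP (cat.), CH2Cl2, 0 °C
Reagents that add atoms: methyl chloroformate, COC(=O)Cl
Why: O‑acylation of the secondary allylic alcohol under weakly basic conditions installs the carbonate that will later serve as leaving group and internal base source.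

Step 17
Reactants: 26 carbonate
Product: 27 (1S,3R)-1-{(2S)-4-[(tert-butyldiphenylsilyloxy)methyl]-2-[(1S)-1-(methoxycarbonyloxy)-2-methylprop-2-enyl]-5-oxo-2,5-dihydrofuran-3-yl}-3-hydroxy-3-methyl-4-oxo-5-(phenylsulfonyl)pentyl methacrylate
Conditions: HF·pyridine, pyridine, THF, 0 °C → rt
Reagents that add atoms: none
Why: Buffered fluoride desilylation should cleave the enol TES ether (releasing the β‑keto sulfone) and the tertiary TES ether while the primary TBDPS ether, the carbonate and the esters remain.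

Step 18
Reactants: 27 seco β-keto sulfone carbonate
Product: 28 (4E,6R,8S,10R)-10-hydroxy-8-methacryloyloxy-1-oxo-2-(phenylsulfonyl)-13-(tert-butyldiphenylsilyloxy)germacra-4,7(11)-dien-12,6-olide (C2 epimers)
Conditions: Pd2(dba)3·CHCl3 (5 mol%), dppe (12 mol%), THF, 60 °C, syringe-pump addition over 8 h to 2 mM
Reagents that add atoms: none
Why: Zerovalent palladium ionises the secondary allylic carbonate at C5 with inversion to the cationic η3‑(2‑methylallyl)palladium unit C3–C4–C5 plus CO2 and methoxide; methoxide deprotonates the β‑keto sulfone at C2 (the only carbon acid near pKa 12, enolisable only on this side because C10 is quaternary), and the soft carbanion attacks the unsubstituted terminus C3 anti to the metal, forming C2–C3 and returning the catalyst. The closest known reaction type is the intramolecular Tsuji–Trost alkylation of sulfonyl‑stabilised carbanions by allylic carbonates under neutral, high‑dilution conditions, which is established for medium and large carbocycles. The ten‑membered carbocycle closes by attack at the distal allyl terminus (10‑endo with respect to the allyl unit), whereas the eight‑membered alternative would need attack at C5, which is branched and deactivated by the C6 oxygen. No permanent stereocentre is made: C2 forms as an epimer mixture that step 19 erases, C6, C8 and C10 are untouched, and the C4=C5 geometry should be E because ring closure from the syn‑η3 complex places C6 and C3 trans, the chelating phosphine allowing syn/anti equilibration before the slow cyclisation. The step needs substitution to win over loss of the acidic C6–H from the allyl complex (giving the conjugated ylidene‑butenolide) and over oligomerisation; the first is countered by fast proton transfer from C2–H to methoxide and by the bidentate ligand, the second by slow addition at about 2 mM.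

Step 19
Reactants: 28 macrocyclic β-keto sulfone
Product: 29 (4E,6R,8S,10R)-10-hydroxy-8-methacryloyloxy-1-oxo-13-(tert-butyldiphenylsilyloxy)germacra-4,7(11)-dien-12,6-olide
Conditions: SmI2 (2.5 equiv), THF/MeOH, −78 °C
Reagents that add atoms: none
Why: Reductive desulfonylation by single‑electron transfer, which should cleave the α‑sulfonyl ketone within minutes at −78 °C, far faster than the free α‑hydroxy ketone, the methacrylate or the butenolide, the samarium enolate being protonated by methanol.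

Step 20
Reactants: 29 silyl ether ketol
Product: 30 (4E,6R,8S,10R)-10,13-dihydroxy-8-methacryloyloxy-1-oxogermacra-4,7(11)-dien-12,6-olide
Conditions: HF·pyridine, THF, 0 °C → rt
Reagents that add atoms: none
Why: Non‑basic fluoride cleavage of the primary TBDPS ether frees the C13 alcohol without the base that would epimerise C6 through the furanolate.

Step 21
Reactants: 30 diol
Product: 31 (4E,6R,8S,10R)-10,13-diacetoxy-8-methacryloyloxy-1-oxogermacra-4,7(11)-dien-12,6-olide (CNP0115165.1)
Conditions: Ac2O, Sc(OTf)3 (2 mol%), MeCN, −20 °C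
Reagents that add atoms: acetic anhydride, CC(=O)OC(C)=O
Why: Lewis‑acid‑catalysed acetylation should esterify both the primary alcohol and the hindered tertiary ketol without base, which matters because a furanolate formed by base would expel the new C13 acetate.

**Compound list**
1 | (S)-lactic acid | C[C@H](O)C(=O)O | starting material
2 | pivalaldehyde | CC(C)(C)C=O | starting material
3 | (2S,5S)-2-tert-butyl-5-methyl-1,3-dioxolan-4-one | C[C@@H]1O[C@H](C(C)(C)C)OC1=O | intermediate
4 | allyl bromide | C=CCBr | starting material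
5 | lithium (S)-2-tert-butyl-5-methyl-1,3-dioxol-4-olate (enolate of 3) | CC1=C(O[Li])O[C@@H](C(C)(C)C)O1 | intermediate
6 | (2S,5R)-5-allyl-2-tert-butyl-5-methyl-1,3-dioxolan-4-one | C[C@]1(CC=C)O[C@H](C(C)(C)C)OC1=O | intermediate
7 | methyl phenyl sulfone | CS(=O)(=O)c1ccccc1 | starting material
8 | (R)-3-hydroxy-3-methyl-1-(phenylsulfonyl)hex-5-en-2-one | C=CC[C@@](C)(O)C(=O)CS(=O)(=O)c1ccccc1 | intermediate
9 | (1Z,3R)-3-methyl-1-(phenylsulfonyl)-2,3-bis(triethylsilyloxy)hexa-1,5-diene | C=CC[C@@](C)(O[Si](CC)(CC)CC)/C(O[Si](CC)(CC)CC)=C/S(=O)(=O)c1ccccc1 | intermediate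
10 | ozonide (1,2,4-trioxolane) of the terminal alkene of 9 | C1OC(C[C@@](C)(O[Si](CC)(CC)CC)/C(O[Si](CC)(CC)CC)=C/S(=O)(=O)c2ccccc2)OO1 | intermediate
11 | (3R,4Z)-3-methyl-5-(phenylsulfonyl)-3,4-bis(triethylsilyloxy)pent-4-enal | O=CC[C@@](C)(O[Si](CC)(CC)CC)/C(O[Si](CC)(CC)CC)=C/S(=O)(=O)c1ccccc1 | intermediate
12 | 2-butyne-1,4-diol | OCC#CCO | starting material
13 | 4-(tert-butyldiphenylsilyloxy)but-2-yn-1-ol | OCC#CCO[Si](c1ccccc1)(c1ccccc1)C(C)(C)C | intermediate
14 | 4-(tert-butyldiphenylsilyloxy)but-2-yn-1-yl methyl carbonate | COC(=O)OCC#CCO[Si](c1ccccc1)(c1ccccc1)C(C)(C)C | intermediate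
15 | methyl 2-[(tert-butyldiphenylsilyloxy)methyl]buta-2,3-dienoate | C=C=C(CO[Si](c1ccccc1)(c1ccccc1)C(C)(C)C)C(=O)OC | intermediate
16 | 3-[(tert-butyldiphenylsilyloxy)methyl]-4-iodofuran-2(5H)-one | O=C1OCC(I)=C1CO[Si](c2ccccc2)(c2ccccc2)C(C)(C)C | intermediate
17 | 2-(tert-butyldimethylsilyloxy)-3-[(tert-butyldiphenylsilyloxy)methyl]-4-iodofuran | CC(C)(C)[Si](C)(C)Oc1occ(I)c1CO[Si](c2ccccc2)(c2ccccc2)C(C)(C)C | intermediate
18 | [5-(tert-butyldimethylsilyloxy)-4-((tert-butyldiphenylsilyloxy)methyl)furan-3-yl]magnesium chloride | CC(C)(C)[Si](C)(C)Oc1occ([Mg]Cl)c1CO[Si](c2ccccc2)(c2ccccc2)C(C)(C)C | intermediate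
19 | furyl carbinol, (3R,4Z), C1 epimers | OC(C[C@@](C)(O[Si](CC)(CC)CC)/C(O[Si](CC)(CC)CC)=C/S(=O)(=O)c1ccccc1)c1coc(O[Si](C)(C)C(C)(C)C)c1CO[Si](c2ccccc2)(c2ccccc2)C(C)(C)C | intermediate
20 | furyl ketone, (3R,4Z) | O=C(C[C@@](C)(O[Si](CC)(CC)CC)/C(O[Si](CC)(CC)CC)=C/S(=O)(=O)c1ccccc1)c1coc(O[Si](C)(C)C(C)(C)C)c1CO[Si](c2ccccc2)(c2ccccc2)C(C)(C)C | intermediate
21 | furyl carbinol, (1S,3R,4Z) | O[C@@H](C[C@@](C)(O[Si](CC)(CC)CC)/C(O[Si](CC)(CC)CC)=C/S(=O)(=O)c1ccccc1)c1coc(O[Si](C)(C)C(C)(C)C)c1CO[Si](c2ccccc2)(c2ccccc2)C(C)(C)C | intermediate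
22 | furyl methacrylate, (1S,3R,4Z) | C=C(C)C(=O)O[C@@H](C[C@@](C)(O[Si](CC)(CC)CC)/C(O[Si](CC)(CC)CC)=C/S(=O)(=O)c1ccccc1)c1coc(O[Si](C)(C)C(C)(C)C)c1CO[Si](c2ccccc2)(c2ccccc2)C(C)(C)C | intermediate
23 | methacrolein | C=C(C)C=O | starting material
24 | trichlorosilyl ether of aldol 25 | C=C(C)C(=O)O[C@@H](C[C@@](C)(O[Si](CC)(CC)CC)/C(O[Si](CC)(CC)CC)=C/S(=O)(=O)c1ccccc1)C1=C(CO[Si](c2ccccc2)(c2ccccc2)C(C)(C)C)C(=O)O[C@@H]1[C@@H](O[Si](Cl)(Cl)Cl)C(C)=C | intermediate
25 | butenolide aldol, (1S,3R,4Z), ring C2 S, carbinol S | C=C(C)C(=O)O[C@@H](C[C@@](C)(O[Si](CC)(CC)CC)/C(O[Si](CC)(CC)CC)=C/S(=O)(=O)c1ccccc1)C1=C(CO[Si](c2ccccc2)(c2ccccc2)C(C)(C)C)C(=O)O[C@@H]1[C@@H](O)C(C)=C | intermediate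
26 | allylic methyl carbonate of 25 | C=C(C)C(=O)O[C@@H](C[C@@](C)(O[Si](CC)(CC)CC)/C(O[Si](CC)(CC)CC)=C/S(=O)(=O)c1ccccc1)C1=C(CO[Si](c2ccccc2)(c2ccccc2)C(C)(C)C)C(=O)O[C@@H]1[C@@H](OC(=O)OC)C(C)=C | intermediate
27 | seco β-keto sulfone carbonate (key-step precursor) | C=C(C)C(=O)O[C@@H](C[C@@](C)(O)C(=O)CS(=O)(=O)c1ccccc1)C1=C(CO[Si](c2ccccc2)(c2ccccc2)C(C)(C)C)C(=O)O[C@@H]1[C@@H](OC(=O)OC)C(C)=C | intermediate
28 | (4E,6R,8S,10R)-10-hydroxy-8-methacryloyloxy-1-oxo-2-(phenylsulfonyl)-13-(tert-butyldiphenylsilyloxy)germacra-4,7(11)-dien-12,6-olide, C2 epimers | C=C(C)C(=O)O[C@H]1C[C@@](C)(O)C(=O)C(S(=O)(=O)c3ccccc3)C/C(C)=C/[C@H]2OC(=O)C(CO[Si](c3ccccc3)(c3ccccc3)C(C)(C)C)=C12 | intermediate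
29 | (4E,6R,8S,10R)-10-hydroxy-8-methacryloyloxy-1-oxo-13-(tert-butyldiphenylsilyloxy)germacra-4,7(11)-dien-12,6-olide | C=C(C)C(=O)O[C@H]1C[C@@](C)(O)C(=O)CC/C(C)=C/[C@H]2OC(=O)C(CO[Si](c3ccccc3)(c3ccccc3)C(C)(C)C)=C12 | intermediate
30 | (4E,6R,8S,10R)-10,13-dihydroxy-8-methacryloyloxy-1-oxogermacra-4,7(11)-dien-12,6-olide | C=C(C)C(=O)O[C@H]1C[C@@](C)(O)C(=O)CC/C(C)=C/[C@H]2OC(=O)C(CO)=C12 | intermediate
31 | (4E,6R,8S,10R)-10,13-diacetoxy-8-methacryloyloxy-1-oxogermacra-4,7(11)-dien-12,6-olide (CNP0115165.1) | C=C(C)C(=O)O[C@H]1C[C@@](C)(OC(C)=O)C(=O)CC/C(C)=C/[C@H]2OC(=O)C(COC(C)=O)=C12 | target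

**Totals:** 21 steps; longest linear sequence 16 steps (steps 1–5 or 6–10, then 11–21).

**Three steps most likely to fail**

Step 18 (macrocyclisation). What may go wrong: elimination from the allylpalladium intermediate by loss of the acidic C6–H (giving the conjugated ylidene‑butenolide), closure to the 4Z ring, or oligomerisation. Fallback (sets out from 25, rejoins at 28): buffered HF·pyridine removes both TES groups of 25 to give the desilylated diol F1. Thionyl chloride in ether at 0 °C then converts the isopropenyl carbinol with allylic transposition (SNi′) into the primary (E)-allylic chloride F2. Cs2CO3 in MeCN under high dilution closes the ring by a classical intramolecular SN2 alkylation of the sulfonyl‑stabilised carbanion, giving 28 without a metal–allyl intermediate.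

Step 15 (vinylogous aldol). What may go wrong: poor facial selectivity at the furan because the neighbouring C8 centre overrides the catalyst, α‑ instead of γ‑attack, or Lewis‑acid ionisation of the furylmethyl ester. Fallback (sets out from 17, 23 and 11, rejoins at 25): the same catalytic aldol is run on achiral 17, where no substrate bias exists, to give the iodobutenolide aldol F3. PMB trichloroacetimidate with catalytic TfOH gives the PMB ether F4, and (Me3Sn)2 with Pd(PPh3)4 gives the vinylstannane F5. Separately, Pinnick oxidation of 11 gives the acid F6, and oxalyl chloride with catalytic DMF gives the acid chloride F7. Stille acylation of F5 with F7 (Pd2(dba)3·CHCl3, AsPh3) gives the butenolide ketone F8. CBS reduction with the (R)-oxazaborolidine gives the (S)-alcohol F9, methacryloyl chloride/pyridine gives the methacrylate F10, and DDQ removes the PMB group to give 25.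

Step 21 (double acetylation). What may go wrong: incomplete esterification of the hindered tertiary ketol, or Lewis‑acid‑induced transannular cyclisation or ionisation of the allylic lactone. Fallback (sets out from 29, rejoins at 31): the tertiary ketol is acetylated first with Ac2O, DMAP and Et3N at 40 °C, while C13 still carries the silyl ether and no β‑acyloxy leaving group exists, giving the tertiary acetate F11. HF·pyridine then gives the primary alcohol F12, and Ac2O/pyridine at 0 °C acetylates it to 31.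

Further compounds
F1 | step 18 | desilylated diol of 25 (free C5 carbinol, C10 hydroxyl and β-keto sulfone) | C=C(C)C(=O)O[C@@H](C[C@@](C)(O)C(=O)CS(=O)(=O)c1ccccc1)C1=C(CO[Si](c2ccccc2)(c2ccccc2)C(C)(C)C)C(=O)O[C@@H]1[C@@H](O)C(C)=C
F2 | step 18 | primary (E)-allylic chloride (C3 chloride, 4E alkene) | C=C(C)C(=O)O[C@@H](C[C@@](C)(O)C(=O)CS(=O)(=O)c1ccccc1)C1=C(CO[Si](c2ccccc2)(c2ccccc2)C(C)(C)C)C(=O)O[C@@H]1/C=C(\C)CCl
F3 | step 15 | (5R)-3-[(tert-butyldiphenylsilyloxy)methyl]-5-[(1S)-1-hydroxy-2-methylprop-2-enyl]-4-iodofuran-2(5H)-one | IC1=C(CO[Si](c2ccccc2)(c2ccccc2)C(C)(C)C)C(=O)O[C@@H]1[C@@H](O)C(C)=C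
F4 | step 15 | PMB ether of F3 | IC1=C(CO[Si](c2ccccc2)(c2ccccc2)C(C)(C)C)C(=O)O[C@@H]1[C@@H](OCc2ccc(OC)cc2)C(C)=C
F5 | step 15 | 4-(trimethylstannyl)butenolide from F4 | C[Sn](C)(C)C1=C(CO[Si](c2ccccc2)(c2ccccc2)C(C)(C)C)C(=O)O[C@@H]1[C@@H](OCc2ccc(OC)cc2)C(C)=C
F6 | step 15 | (3R,4Z)-3-methyl-5-(phenylsulfonyl)-3,4-bis(triethylsilyloxy)pent-4-enoic acid | OC(=O)C[C@@](C)(O[Si](CC)(CC)CC)/C(O[Si](CC)(CC)CC)=C/S(=O)(=O)c1ccccc1
F7 | step 15 | (3R,4Z)-3-methyl-5-(phenylsulfonyl)-3,4-bis(triethylsilyloxy)pent-4-enoyl chloride | ClC(=O)C[C@@](C)(O[Si](CC)(CC)CC)/C(O[Si](CC)(CC)CC)=C/S(=O)(=O)c1ccccc1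
F8 | step 15 | butenolide C8 ketone with PMB ether | O=C(C[C@@](C)(O[Si](CC)(CC)CC)/C(O[Si](CC)(CC)CC)=C/S(=O)(=O)c1ccccc1)C1=C(CO[Si](c2ccccc2)(c2ccccc2)C(C)(C)C)C(=O)O[C@@H]1[C@@H](OCc2ccc(OC)cc2)C(C)=C
F9 | step 15 | (S)-C8 alcohol with PMB ether | O[C@@H](C[C@@](C)(O[Si](CC)(CC)CC)/C(O[Si](CC)(CC)CC)=C/S(=O)(=O)c1ccccc1)C1=C(CO[Si](c2ccccc2)(c2ccccc2)C(C)(C)C)C(=O)O[C@@H]1[C@@H](OCc2ccc(OC)cc2)C(C)=C
F10 | step 15 | C8 methacrylate with PMB ether | C=C(C)C(=O)O[C@@H](C[C@@](C)(O[Si](CC)(CC)CC)/C(O[Si](CC)(CC)CC)=C/S(=O)(=O)c1ccccc1)C1=C(CO[Si](c2ccccc2)(c2ccccc2)C(C)(C)C)C(=O)O[C@@H]1[C@@H](OCc2ccc(OC)cc2)C(C)=C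
F11 | step 21 | (4E,6R,8S,10R)-10-acetoxy-8-methacryloyloxy-1-oxo-13-(tert-butyldiphenylsilyloxy)germacra-4,7(11)-dien-12,6-olide | C=C(C)C(=O)O[C@H]1C[C@@](C)(OC(C)=O)C(=O)CC/C(C)=C/[C@H]2OC(=O)C(CO[Si](c3ccccc3)(c3ccccc3)C(C)(C)C)=C12
F12 | step 21 | (4E,6R,8S,10R)-10-acetoxy-13-hydroxy-8-methacryloyloxy-1-oxogermacra-4,7(11)-dien-12,6-olide | C=C(C)C(=O)O[C@H]1C[C@@](C)(OC(C)=O)C(=O)CC/C(C)=C/[C@H]2OC(=O)C(CO)=C12
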